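The route rests on cutting the exocyclic C6–CH2 bond of the 1,2-dioxane ring (O1–O2–C3–C4–C5–C6), between the homofarnesyl chain and the quaternary ring carbon. C6 is bonded to ring oxygen O1, so a 6-methoxy-6-methyl-1,2-dioxane (cyclic peroxyketal) is a latent peroxycarbenium ion C6=O1(+). In one operation the key step couples this small chiral ring acid, silylated in the flask and already carrying the C3 and side-chain stereocentres, to bis(homofarnesyl)zinc: it forms the C–C bond, sets the quaternary stereocentre C6 by axial attack cis to the C3 substituent and releases the natural product itself. The peroxyketal comes from a syn-crotylation adduct by sulfonate displacement with inversion.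

Key step: step 7

Remark: the target is (2S) in the side chain and (3S,6S) in the ring; compounds 7, 8, 9, 10 and 13 are carried as mixtures at the ketal carbon, which becomes planar in step 7.

Step 1
Reactants: 1 5-hexen-2-one
Product: 2 4-oxopentanal
Conditions: O3, CH2Cl2, −78 °C; Me2S, −78 °C to rt
Reagents that add atoms: ozone, [O-][O+]=O
Why: Ozonolysis (Criegee mechanism) of the only C=C bond with reductive work-up should give the aldehyde without touching the methyl ketone; no stereocentre is formed.

Step 2
Reactants: 2 4-oxopentanal; 3 (Z)-but-2-ene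
Product: 5 (5R,6R)-5-hydroxy-6-methyloct-7-en-2-one, via (Z)-crotyldiisopinocampheylborane 4 (not isolated)
Conditions: 3, KOtBu, n-BuLi, THF, −78 to −45 °C; (−)-Ipc2BOMe, −78 °C; BF3·OEt2; then 2, −78 °C; NaOH, H2O2, 0 °C to rt
Reagents that add atoms: none
Why: Brown asymmetric crotylboration through a closed chair transition state should translate the Z geometry into the syn relationship, while the isopinocampheyl groups derived from (+)-α-pinene direct the crotyl unit to the Si face of the aldehyde to set (5R,6R), and the aldehyde reacts at −78 °C far faster than the methyl ketone.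

Step 3
Reactants: 5 (5R,6R)-5-hydroxy-6-methyloct-7-en-2-one
Product: 6 (3R,4R)-3-methyl-7-oxooct-1-en-4-yl methanesulfonate
Conditions: MsCl, Et3N, CH2Cl2, −20 to 0 °C
Reagents that add atoms: methanesulfonyl chloride, CS(=O)(=O)Cl
Why: Sulfonylation of the secondary alcohol takes place on oxygen with retention at the carbinol carbon and prepares it for displacement.

Step 4
Reactants: 6 (3R,4R)-3-methyl-7-oxooct-1-en-4-yl methanesulfonate
Product: 8 (3S)-3-[(2R)-but-3-en-2-yl]-6-methoxy-6-methyl-1,2-dioxane, via methoxy hydroperoxide mesylate 7 (not isolated)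
Conditions: urea·H2O2, Sc(OTf)3 (cat.), MeOH, 0 °C to rt; then KOtBu, 18-crown-6, THF, 0 °C
Reagents that add atoms: hydrogen peroxide (used as its urea adduct), OO; methanol, CO
Why: Acid-catalysed perhydrolysis of the methyl ketone in methanol should give the α-methoxy hydroperoxide, whose potassium salt closes the ring by intramolecular SN2 alkylation of a hydroperoxy ketal (6-exo-tet), the inversion at the sulfonate carbon setting the (S) configuration of C3.

Step 5
Reactants: 8 (3S)-3-[(2R)-but-3-en-2-yl]-6-methoxy-6-methyl-1,2-dioxane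
Product: 10 (2S)-2-[(3S)-6-methoxy-6-methyl-1,2-dioxan-3-yl]propanoic acid, via peroxyketal aldehyde 9 (not isolated)
Conditions: O3, CH2Cl2, −78 °C; Me2S; then NaClO2, NaH2PO4, 2-methyl-2-butene, t-BuOH/H2O, 0 °C
Reagents that add atoms: ozone, [O-][O+]=O; sodium chlorite, [Na+].[O-]Cl=O
Why: Ozonolysis of the vinyl group followed by Pinnick oxidation under buffered, weakly acidic conditions should turn the latent carboxyl carbon into the acid without enolising the α-stereocentre or disturbing the peroxyketal, so the (2S) centre is retained.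

Step 6
Reactants: 11 (3E,7E)-homofarnesol
Product: 12 (3E,7E)-1-bromo-4,8,12-trimethyltrideca-3,7,11-triene (homofarnesyl bromide)
Conditions: CBr4, PPh3, CH2Cl2, 0 °C
Reagents that add atoms: carbon tetrabromide, BrC(Br)(Br)Br
Why: Appel bromination converts the primary homoallylic alcohol into the bromide under neutral conditions that leave the three trisubstituted alkenes and their E geometry untouched.

Step 7
Reactants: 10 (2S)-2-[(3S)-6-methoxy-6-methyl-1,2-dioxan-3-yl]propanoic acid; 12 homofarnesyl bromide
Product: 17 (2S)-2-[(3S,6S)-6-methyl-6-[(3E,7E)-4,8,12-trimethyltrideca-3,7,11-trien-1-yl]-1,2-dioxan-3-yl]propanoic acid (CNP0179915.1), via trimethylsilyl ester 13 (not isolated), via homofarnesylmagnesium bromide 14 (not isolated), via bis(homofarnesyl)zinc 15 (not isolated), via silyl ester of coupled acid 16 (not isolated)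
Conditions: 10: HMDS, CH2Cl2, 40 °C, evaporate; 12: Mg, THF, rt, then ZnCl2 (0.5 equiv), 0 °C, 1,4-dioxane, decant from magnesium salts; 13 + 15 (2 equiv), CH2Cl2, −78 °C, TMSOTf (1.2 equiv), −78 to −40 °C; aqueous citrate buffer pH 4
Reagents that add atoms: none
Why: Proposed new method: TMSOTf silylates and expels the methoxy group of 13 to give the six-membered peroxycarbenium ion C6=O1(+), and the primary C–Zn bond of 15 then delivers the homofarnesyl CH2 to C6, after which the buffered work-up cleaves the silyl ester to the free acid. The closest known reaction types are the allylsilane and silyl enol ether alkylations of peroxyketal-derived peroxycarbenium ions and the TMSOTf-promoted transfer of primary alkyl groups from dialkylzincs to cyclic oxocarbenium ions generated from α-acetoxy ethers; an alkylzinc has not been shown on a peroxycarbenium ion. No ring is closed. The new quaternary stereocentre C6 is controlled by the ring: the cation should adopt the half-chair that keeps the C3 side chain pseudo-equatorial and the nucleophile should enter along the axial trajectory that leads directly to the chair, which places the incoming chain cis to the C3 substituent and the methyl group equatorial, that is (6S). The step needs attack at carbon and not at a peroxide oxygen, and capture of the cation by the C–Zn bond in preference to the three trisubstituted alkenes; the first should be secured by the higher basicity of the methoxy oxygen toward the silyl Lewis acid and the low reactivity of salt-free dialkylzinc toward dialkyl peroxides at −78 °C, the second by the greater nucleophilicity of the σ C–Zn bond and by keeping the zinc reagent in excess over the cation.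

Compound list
1 | 5-hexen-2-one | CC(=O)CCC=C | starting material
2 | 4-oxopentanal | CC(=O)CCC=O | intermediate
3 | (Z)-but-2-ene | C/C=C\C | starting material
4 | (Z)-crotyldiisopinocampheylborane, Ipc groups from (+)-α-pinene | C/C=C\CB([C@@H]1C[C@@H]2C[C@@H](C2(C)C)[C@H]1C)[C@@H]1C[C@@H]2C[C@@H](C2(C)C)[C@H]1C | intermediate (not isolated)
5 | (5R,6R)-5-hydroxy-6-methyloct-7-en-2-one | CC(=O)CC[C@@H](O)[C@H](C)C=C | intermediate
6 | (3R,4R)-3-methyl-7-oxooct-1-en-4-yl methanesulfonate | CC(=O)CC[C@@H](OS(C)(=O)=O)[C@H](C)C=C | intermediate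
7 | (3R,4R)-7-hydroperoxy-7-methoxy-3-methyloct-1-en-4-yl methanesulfonate (both C7 epimers) | COC(C)(OO)CC[C@@H](OS(C)(=O)=O)[C@H](C)C=C | intermediate (not isolated)
8 | (3S)-3-[(2R)-but-3-en-2-yl]-6-methoxy-6-methyl-1,2-dioxane (both C6 epimers) | COC1(C)CC[C@@H]([C@H](C)C=C)OO1 | intermediate
9 | (2S)-2-[(3S)-6-methoxy-6-methyl-1,2-dioxan-3-yl]propanal | COC1(C)CC[C@@H]([C@H](C)C=O)OO1 | intermediate (not isolated)
10 | (2S)-2-[(3S)-6-methoxy-6-methyl-1,2-dioxan-3-yl]propanoic acid | COC1(C)CC[C@@H]([C@H](C)C(=O)O)OO1 | intermediate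
11 | (3E,7E)-4,8,12-trimethyltrideca-3,7,11-trien-1-ol (homofarnesol) | CC(C)=CCC/C(C)=C/CC/C(C)=C/CCO | starting material
12 | (3E,7E)-1-bromo-4,8,12-trimethyltrideca-3,7,11-triene | CC(C)=CCC/C(C)=C/CC/C(C)=C/CCBr | intermediate
13 | trimethylsilyl (2S)-2-[(3S)-6-methoxy-6-methyl-1,2-dioxan-3-yl]propanoate | COC1(C)CC[C@@H]([C@H](C)C(=O)O[Si](C)(C)C)OO1 | intermediate (not isolated)
14 | homofarnesylmagnesium bromide | CC(C)=CCC/C(C)=C/CC/C(C)=C/CC[Mg]Br | intermediate (not isolated)
15 | bis[(3E,7E)-4,8,12-trimethyltrideca-3,7,11-trien-1-yl]zinc | CC(C)=CCC/C(C)=C/CC/C(C)=C/CC[Zn]CC/C=C(\C)CC/C=C(\C)CCC=C(C)C | intermediate (not isolated)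
16 | trimethylsilyl ester of 17 | CC(C)=CCC/C(C)=C/CC/C(C)=C/CC[C@@]1(C)CC[C@@H]([C@H](C)C(=O)O[Si](C)(C)C)OO1 | intermediate (not isolated)
17 | (2S)-2-[(3S,6S)-6-methyl-6-[(3E,7E)-4,8,12-trimethyltrideca-3,7,11-trien-1-yl]-1,2-dioxan-3-yl]propanoic acid | CC(C)=CCC/C(C)=C/CC/C(C)=C/CC[C@@]1(C)CC[C@@H]([C@H](C)C(=O)O)OO1 | target

Total step count: 7. Longest linear sequence: 6 steps (1, 2, 3, 4, 5, 7).

Steps most likely to fail

1. Step 7. The alkylzinc may attack a peroxide oxygen (ring opening to ethers) instead of C6. The cation may also be captured by a trisubstituted alkene or lose a proton to an enol peroxide. The fallback uses known chemistry, sets out from acid 10 and comes back at target 17. Esterification with TMSCHN2 gives methyl (2S)-2-[(3S)-6-methoxy-6-methyl-1,2-dioxan-3-yl]propanoate F1. The established Hosomi–Sakurai-type allylation of the peroxyketal (allyltrimethylsilane, TMSOTf, CH2Cl2, −78 °C) forms the same C6–CH2 bond with the same axial sense and gives methyl (2S)-2-[(3S,6R)-6-methyl-6-(prop-2-en-1-yl)-1,2-dioxan-3-yl]propanoate F2. Ozonolysis with NaBH4 work-up gives methyl (2S)-2-[(3S,6R)-6-(2-hydroxyethyl)-6-methyl-1,2-dioxan-3-yl]propanoate F3, and Appel iodination (I2, PPh3, imidazole) gives methyl (2S)-2-[(3S,6R)-6-(2-iodoethyl)-6-methyl-1,2-dioxan-3-yl]propanoate F4. Separately, purchased (E)-geranylacetone is converted with LDA and ClP(O)(OEt)2 into diethyl (5E)-6,10-dimethylundeca-1,5,9-trien-2-yl phosphate F5, which a second portion of LDA eliminates to (5E)-6,10-dimethylundeca-5,9-dien-1-yne F6. Zirconium-catalysed methylalumination (Me3Al, Cp2ZrCl2) gives dimethyl[(1E,5E)-2,6,10-trimethylundeca-1,5,9-trien-1-yl]alumane F7, and iodine gives (1E,5E)-1-iodo-2,6,10-trimethylundeca-1,5,9-triene F8. Zinc insertion into F4 (Zn dust, LiCl, THF) gives the alkylzinc iodide of F4 F9. Negishi coupling of this with F8 [Pd(dppf)Cl2, THF, rt] gives methyl (2S)-2-[(3S,6S)-6-methyl-6-[(3E,7E)-4,8,12-trimethyltrideca-3,7,11-trien-1-yl]-1,2-dioxan-3-yl]propanoate F10, the chain now being completed at the CH2–CH= bond two atoms further out. LiOH in THF/H2O at 0 °C then gives 17.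

2. Step 4. The 6-exo displacement at the β-branched secondary carbon may be slow, so that E2 elimination toward the conjugated diene or over-perhydrolysis of the ketone to a geminal dihydroperoxide takes over. The fallback sets out from mesylate 6 and comes back at 8. Intermolecular SN2 displacement with the caesium salt of 2-methoxyprop-2-yl hydroperoxide (CsOH·H2O, DMF, 0 °C), a weakly basic protected peroxide nucleophile, gives with inversion (5S,6R)-5-[(2-methoxypropan-2-yl)peroxy]-6-methyloct-7-en-2-one F11. PPTS in methanol then removes the ketal protecting group, and the liberated hydroperoxide closes onto the ketone to give the cyclic methyl peroxyketal 8.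

3. Step 2. The unprotected keto aldehyde may self-condense or be lost on isolation (volatile, water-soluble), and competing addition to the ketone would erode chemo- and enantioselectivity. The fallback sets out from 1 and comes back at 5. Ketalisation (ethylene glycol, TsOH, azeotropic removal of water) gives 2-(but-3-en-1-yl)-2-methyl-1,3-dioxolane F12. Ozonolysis (O3; Me2S) gives 3-(2-methyl-1,3-dioxolan-2-yl)propanal F13. The same crotylboration gives (3R,4R)-3-methyl-6-(2-methyl-1,3-dioxolan-2-yl)hex-1-en-4-ol F14, and PPTS in wet acetone returns ketone 5.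

Further compounds
F1 | step 7 | methyl (2S)-2-[(3S)-6-methoxy-6-methyl-1,2-dioxan-3-yl]propanoate | COC1(C)CC[C@@H]([C@H](C)C(=O)OC)OO1
F2 | step 7 | methyl (2S)-2-[(3S,6R)-6-methyl-6-(prop-2-en-1-yl)-1,2-dioxan-3-yl]propanoate | C=CC[C@@]1(C)CC[C@@H]([C@H](C)C(=O)OC)OO1
F3 | step 7 | methyl (2S)-2-[(3S,6R)-6-(2-hydroxyethyl)-6-methyl-1,2-dioxan-3-yl]propanoate | OCC[C@@]1(C)CC[C@@H]([C@H](C)C(=O)OC)OO1
F4 | step 7 | methyl (2S)-2-[(3S,6R)-6-(2-iodoethyl)-6-methyl-1,2-dioxan-3-yl]propanoate | ICC[C@@]1(C)CC[C@@H]([C@H](C)C(=O)OC)OO1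
F5 | step 7 | diethyl (5E)-6,10-dimethylundeca-1,5,9-trien-2-yl phosphate | C=C(OP(=O)(OCC)OCC)CC/C=C(\C)CCC=C(C)C
F6 | step 7 | (5E)-6,10-dimethylundeca-5,9-dien-1-yne | C#CCC/C=C(\C)CCC=C(C)C
F7 | step 7 | dimethyl[(1E,5E)-2,6,10-trimethylundeca-1,5,9-trien-1-yl]alumane | C[Al](C)/C=C(\C)CC/C=C(\C)CCC=C(C)C
F8 | step 7 | (1E,5E)-1-iodo-2,6,10-trimethylundeca-1,5,9-triene | I/C=C(\C)CC/C=C(\C)CCC=C(C)C
F9 | step 7 | alkylzinc iodide of F4 | I[Zn]CC[C@@]1(C)CC[C@@H]([C@H](C)C(=O)OC)OO1
F10 | step 7 | methyl (2S)-2-[(3S,6S)-6-methyl-6-[(3E,7E)-4,8,12-trimethyltrideca-3,7,11-trien-1-yl]-1,2-dioxan-3-yl]propanoate | CC(C)=CCC/C(C)=C/CC/C(C)=C/CC[C@@]1(C)CC[C@@H]([C@H](C)C(=O)OC)OO1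
F11 | step 4 | (5S,6R)-5-[(2-methoxypropan-2-yl)peroxy]-6-methyloct-7-en-2-one | CC(=O)CC[C@H](OOC(C)(C)OC)[C@H](C)C=C
F12 | step 2 | 2-(but-3-en-1-yl)-2-methyl-1,3-dioxolane | CC1(CCC=C)OCCO1
F13 | step 2 | 3-(2-methyl-1,3-dioxolan-2-yl)propanal | CC1(CCC=O)OCCO1
F14 | step 2 | (3R,4R)-3-methyl-6-(2-methyl-1,3-dioxolan-2-yl)hex-1-en-4-ol | CC1(CC[C@@H](O)[C@H](C)C=C)OCCO1
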